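**Retrosynthetic overview**
- The dihydropyran enol ether is unveiled last, by methylenating a δ-lactone carbonyl and moving the C=C into the ring.
- That lactone is cut at the ring–ring C–C bond into two C7 halves: a bromo-δ-lactone (as its enolate) and a 3-bromo-4-chloro-4-methylcyclohexanone. An aldol joins them and the resulting tertiary OH is replaced by H.
- Cyclohexanone half: an asymmetric Diels–Alder reaction (isoprene + acrolein) builds the ring; the CHO-bearing centre directs BrCl addition and is then excised by enol ether ozonolysis.
- Lactone half: enantioselective bromochlorination of prenol, two-carbon extension, then bromonium-mediated lactonisation builds the oxanone ring.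
- Ring order: cyclohexane and oxanone are made separately; the dihydropyran forms last from the oxanone.

Assumption: the (5S)-imidazolidinone is taken to give the (R)-aldehyde and the Burns ligand enantiomer is chosen to give the (2R)-bromide; if either sense is reversed, the mirror-image catalyst is used.

**Cyclohexanone fragment**

Step 1
Reactants: 1 isoprene; 2 acrolein
Product: 3 (R)-4-methylcyclohex-3-ene-1-carbaldehyde
Conditions: (5S)-5-benzyl-2,2,3-trimethylimidazolidin-4-one·HCl (10–20 mol %), MeCN/H2O 95:5, −10 °C to rt
Reagents that add atoms: none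
Why: Iminium-catalysed enantioselective Diels–Alder reaction; isoprene adds "para" and the catalyst's benzyl group blocks one face of the iminium, setting C1 as R (about 85–90% ee expected).

Step 2
Reactants: 3
Product: 4 (1R,3S,4S)-3-bromo-4-chloro-4-methylcyclohexane-1-carbaldehyde
Conditions: n-Bu4N[BrCl2] (1.1 equiv), CH2Cl2, −78 to −20 °C
Reagents that add atoms: tetrabutylammonium dichlorobromate, written as the Bu4N+ Cl−·BrCl ion pair, CCCC[N+](CCCC)(CCCC)CCCC.[Cl-].ClBr
Why: Anti bromochlorination via a bromonium ion, with chloride opening at the tertiary carbon in a trans-diaxial sense with CHO equatorial (the limonene-type outcome), so Br enters on the face opposite CHO and C3/C4 are set as S,S from C1.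

Step 3
Reactants: 4
Product: 5 tert-butyl{[(3S,4S)-3-bromo-4-chloro-4-methylcyclohexylidene]methoxy}dimethylsilane (E/Z mixture)
Conditions: TBSOTf, Et3N, CH2Cl2, 0 °C to rt
Reagents that add atoms: TBSOTf, CC(C)(C)[Si](C)(C)OS(=O)(=O)C(F)(F)F
Why: Soft enolisation and O-silylation of the α-branched aldehyde gives the exocyclic silyl enol ether; C1 has done its job as control element and becomes sp2.

Step 4
Reactants: 5
Product: 6 (3S,4S)-3-bromo-4-chloro-4-methylcyclohexan-1-one
Conditions: O3, CH2Cl2, −78 °C; then Me2S; neutral work-up, used cold without storage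
Reagents that add atoms: ozone, [O-][O+]=O
Why: Ozonolysis of the electron-rich enol ether C=C removes the former formyl carbon and leaves the ketone; neutral conditions avoid HBr loss from the β-bromo ketone.

**Lactone fragment**

Step 5
Reactants: 7 prenol (3-methylbut-2-en-1-ol)
Product: 8 (2R)-2-bromo-3-chloro-3-methylbutan-1-ol
Conditions: NBS, ClTi(OiPr)3, Burns chiral tridentate Schiff-base ligand (10–20 mol %), hexanes, −20 °C
Reagents that add atoms: N-bromosuccinimide, O=C1CCC(=O)N1Br; chlorotitanium triisopropoxide, CC(C)O[Ti](Cl)(OC(C)C)OC(C)C
Why: Ti-catalysed enantioselective bromochlorination of an allylic alcohol (Burns); Br goes to C2 and chloride to the tertiary C3 (anti, Markovnikov), setting the CHBr centre as R.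

Step 6
Reactants: 8
Product: 9 (2R)-2-bromo-3-chloro-3-methylbutyl trifluoromethanesulfonate
Conditions: Tf2O, 2,6-lutidine, CH2Cl2, −78 °C; used immediately
Reagents that add atoms: triflic anhydride, FC(F)(F)S(=O)(=O)OS(=O)(=O)C(F)(F)F
Why: O-sulfonylation of the primary alcohol; the stereocentre is untouched.

Step 7
Reactants: 9; 10 tert-butyl acetate
Product: 11 tert-butyl (4R)-4-bromo-5-chloro-5-methylhexanoate
Conditions: LDA, THF, −78 °C (enolate of 10); then 9, THF/DMPU, −78 to −40 °C
Reagents that add atoms: none
Why: SN2 alkylation of the ester enolate at the primary triflate; the neopentyl-type secondary bromide and the tertiary chloride do not react at this temperature.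

Step 8
Reactants: 11
Product: 12 (5R)-5-bromo-6,6-dimethyloxan-2-one
Conditions: AgBF4 (1.2 equiv), CH2Cl2, 0 °C to rt (alternative: HFIP, 40 °C)
Reagents that add atoms: none
Why: Stereospecific bromonium lactonisation: Ag+ ionises the tertiary chloride with anchimeric help from the anti bromine, and the ester carbonyl opens the bromonium at the tertiary carbon (six-membered ring, loss of isobutylene), with retention at CHBr.

**Coupling and end game**

Step 9
Reactants: 12; 6
Product: 13 (5R)-5-bromo-3-[(3S,4S)-3-bromo-4-chloro-1-hydroxy-4-methylcyclohexyl]-6,6-dimethyloxan-2-one (mixture at lactone C3 and the carbinol carbon)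
Conditions: LDA, THF, −78 °C (enolate used within minutes); anhydrous CeCl3, −78 °C; then 6; AcOH quench at −78 °C
Reagents that add atoms: none
Why: Aldol addition of the lactone (cerium) enolate to the ketone joins the two C7 halves; the weakly basic cerium enolate limits E1cB loss of HBr from 6, the low temperature and short enolate lifetime suppress 1,3-displacement of the ring bromide, and both new centres are erased later.

Step 10
Reactants: 13
Product: 14 (5R)-5-bromo-3-[(1S,3S,4S)-3-bromo-4-chloro-4-methylcyclohexyl]-6,6-dimethyloxan-2-one (both C3 epimers)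
Conditions: Et3SiH (10 equiv), TFA (10 equiv), CH2Cl2, −20 to 0 °C; C1' epimer and mismatched diastereomers removed by chromatography
Reagents that add atoms: none
Why: Ionic hydrogenation (tertiary cation, silane hydride transfer): hydride should add to the ring carbon anti to the axial C–Br of the favoured Br/Cl-diaxial chair, giving after ring flip the all-equatorial 1S isomer; this is a kinetic prediction, not a certainty.

Step 11
Reactants: 14
Product: 15 laucapyranoid A, (3R)-3-bromo-5-[(1S,3S,4S)-3-bromo-4-chloro-4-methylcyclohexyl]-2,2,6-trimethyl-3,4-dihydro-2H-pyran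
Conditions: Tebbe reagent, pyridine (cat.), THF/toluene, −40 to 0 °C; basic work-up; then PPTS (cat.), 4 Å MS, CH2Cl2, rt
Reagents that add atoms: Tebbe reagent, written as Cp2Ti=CH2·ClAlMe2, C=[Ti](C1C=CC=C1)C1C=CC=C1.C[Al](C)Cl
Why: Tebbe carbonyl methylenation of the lactone, then acid-catalysed exo-to-endo enol ether isomerisation to the more stable tetrasubstituted dihydropyran (exocyclic isomer not isolated); the lactone C3 centre disappears, so both epimers converge.

**Compound list**
1 | isoprene | C=CC(C)=C | starting material
2 | acrolein | C=CC=O | starting material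
3 | (R)-4-methylcyclohex-3-ene-1-carbaldehyde | O=C[C@@H]1CCC(C)=CC1 | intermediate
4 | (1R,3S,4S)-3-bromo-4-chloro-4-methylcyclohexane-1-carbaldehyde | O=C[C@@H]1CC[C@](C)(Cl)[C@@H](Br)C1 | intermediate
5 | TBS enol ether of 4 (E/Z) | CC(C)(C)[Si](C)(C)OC=C1CC[C@](C)(Cl)[C@@H](Br)C1 | intermediate
6 | (3S,4S)-3-bromo-4-chloro-4-methylcyclohexan-1-one | O=C1CC[C@](C)(Cl)[C@@H](Br)C1 | intermediate
7 | prenol | CC(C)=CCO | starting material
8 | (2R)-2-bromo-3-chloro-3-methylbutan-1-ol | OC[C@@H](Br)C(C)(C)Cl | intermediate
9 | (2R)-2-bromo-3-chloro-3-methylbutyl triflate | FC(F)(F)S(=O)(=O)OC[C@@H](Br)C(C)(C)Cl | intermediate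
10 | tert-butyl acetate | CC(=O)OC(C)(C)C | starting material
11 | tert-butyl (4R)-4-bromo-5-chloro-5-methylhexanoate | CC(C)(C)OC(=O)CC[C@@H](Br)C(C)(C)Cl | intermediate
12 | (5R)-5-bromo-6,6-dimethyloxan-2-one | O=C1CC[C@@H](Br)C(C)(C)O1 | intermediate
13 | aldol adduct (tertiary alcohol) | O=C1C(C2(O)CC[C@](C)(Cl)[C@@H](Br)C2)C[C@@H](Br)C(C)(C)O1 | intermediate
14 | (5R)-5-bromo-3-[(1S,3S,4S)-3-bromo-4-chloro-4-methylcyclohexyl]-6,6-dimethyloxan-2-one | O=C1C([C@H]2CC[C@](C)(Cl)[C@@H](Br)C2)C[C@@H](Br)C(C)(C)O1 | intermediate
15 | laucapyranoid A | CC1=C([C@H]2CC[C@](C)(Cl)[C@@H](Br)C2)C[C@@H](Br)C(C)(C)O1 | target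

**Step count**
Total: 11 steps. Longest linear sequence: 7 steps (steps 1–4 or 5–8, then 9–11).

**Three steps most likely to fail**
1. Step 10 (stereochemistry at the ring CH, and survival of the tertiary chloride in acid). Fallback: set this centre by enolate protonation instead. Oxidise 4 to its methyl ester and invert C1 by kinetic protonation of the ester enolate (LDA, then a bulky phenol). Reduce and homologate to the cyclohexylacetonitrile, alkylate its anion with triflate 9, convert the nitrile to the methyl ketone, and close the pyran by Ag+-promoted bromonium capture by the ketone oxygen.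
2. Step 9 (HBr elimination from β-bromo ketone 6, or cyclopropane formation from the γ-bromo lactone enolate, under enolate conditions). Fallback: move to a non-basic Lewis-acid coupling. Use the dimethyl ketal of 6 with the silyl ketene acetal of 12 (TMSOTf, −78 °C); the resulting tertiary methyl ether is reduced in the same Et3SiH step.
3. Step 2 (facial and regiochemical control of BrCl addition with only a small CHO group, next to an enolisable aldehyde). Fallback: reagent-controlled acyclic route to 6. Apply the Burns bromochlorination to a mono-protected (Z)-3-methylpent-2-ene-1,5-diol (from 4-methyl-5,6-dihydro-2H-pyran-2-one), convert to the 1,5-bis-electrophile, and ring-close on TosMIC followed by hydrolysis.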